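Two things were asked of me about these flasks: how much open intermediate stands at the end of each, and how that row runs. The earlier runs were what I had to go on.

| flask | substrate | partner | second reagent | capture agent | remark | time |
|---|---|---|---|---|---|---|
| teal | 0.030 M | 0.090 M | 0.11 M | 2 mM | run made earlier |  |
| ochre | 0.11 M | 0.090 M | 0.11 M | 2 mM | run made earlier |  |
| grey | 0.43 M | 0.090 M | 0.11 M | 2 mM | run made earlier |  |
| dawn | 0.025 M | 0.0900 M | 0.110 M | 2.00 mM |  | 2.0 min |
| noon | 0.050 M | 0.0900 M | 0.110 M | 2.00 mM |  | 2.0 min |
| summer | 0.10 M | 0.0900 M | 0.110 M | 2.00 mM |  | 2.0 min |
| spring | 0.20 M | 0.0900 M | 0.110 M | 2.00 mM |  | 2.0 min |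
| midnight | 0.40 M | 0.0900 M | 0.110 M | 2.00 mM |  | 2.0 min |

- teal (time / s: open intermediate / %, product / %): 10.0: 8.2, 1.8; 20.0: 12.8, 7.2; 40.0: 16.2, 20.3; 60.0: 14.5, 33.3; 80.0: 12.7, 42.8
- ochre (time / s: open intermediate / %, product / %): 10.0: 8.6, 2.0; 20.0: 11.9, 6.3; 40.0: 14.0, 17.1; 60.0: 12.1, 26.7; 80.0: 12.1, 34.0
- grey (time / s: open intermediate / %, product / %): 15.0: 8.3, 3.4; 30.0: 8.7, 7.0; 50.0: 7.6, 12.3; 60.0: 5.1, 13.2; 80.0: 4.9, 15.5

(readings scatter by 0.5 percentage points)

- what may be going on: substrate + partner -> open intermediate; second reagent + open intermediate -> product; open intermediate + capture agent -> trapped intermediate
- "hardly changes" means that all values lie within two and a half points (for a concentration: within two and a half percent of the largest)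

1. [open intermediate] at the end for dawn, noon, summer, spring, midnight, in this order
2. how the row runs (falls, then rises / rises, then falls / falls all the way / hardly changes / rises all the way)

I built the flask up one step at a time, in fractions of the charge. For the making step, substrate meeting partner, I added open intermediate and product in the teal run at 40.0 s, which gave 36.5% of the substrate turned over, and from that I read a making constant of 0.135 M⁻¹ s⁻¹. With this step by itself, my reckoning left 27.9% of the substrate in dawn at the end. In midnight, where partner was the limiting reagent, it left 0.508% of the partner and 77.6% of the substrate, so the fraction turned over was 72.1% in dawn and 22.4% in midnight.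

The second step, open intermediate with second reagent to product, let me drop time altogether. Open intermediate in the teal run read highest at 16.2%, and at a peak making equals using, so the fractions standing at that reading gave 0.274. I called this the balance number: the rate of making over the rate of using to product, with every fraction at its whole charge. At any moment, making over using is this number times the fractions of substrate and partner left, divided by the fractions of second reagent and open intermediate, and the row shares teal's charges of partner and second reagent. Setting that ratio to one, and counting all the turnover as product, put dawn at 7.31% of its charge, or 1.83 mM, which I committed to as my mark. The same level in midnight was 0.582%, far under what had been turned over, so I expected midnight to stand above its balance and falling, at a pace this ratio does not give.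

Last came capture, whose charge is 8.00% of the substrate in dawn and 0.500% in midnight. It adds a second way of using, and I did not read its size from the runs, so I put no number on it.

The forecast gave 0.002 M, 0.0045 M, 0.0092 M, 0.0134 M and 0.0121 M, a row that rises, then falls, with dawn above my mark, and it said: “Midnight therefore falls slightly below spring”.

The flasks gave 0.00227 M, 0.00476 M, 0.00939 M, 0.0138 M and 0.0122 M, a row that rises, then falls. The row turns at a substrate charge of 0.23 M; midnight's charge stands above that, and spring's stands below it.

    substrate + partner → open intermediate (k = 0.135 M⁻¹ s⁻¹)
    second reagent + open intermediate → product (k = 0.400 M⁻¹ s⁻¹)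
    open intermediate + capture agent → trapped intermediate (k = 0.699 M⁻¹ s⁻¹)

In dawn the half-life of open intermediate by the step to product was 0.30 min at the end, short against the 2.0 min of the run, and the balance number with the fractions then standing (substrate 27.9%, partner 80.0%, second reagent 86.1%, open intermediate 9.09%) gives making over using to product of 0.781, beside 0.765 for making over all using with each step taken net. In midnight the balance number, with substrate 77.6%, partner 0.512%, second reagent 31.3% and open intermediate 3.06%, gives making over using to product of 0.114.

The earlier runs and the new flask are simulated from invented constants; scatter was added.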